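**Retrosynthetic overview** (locants are those of the 6-oxabicyclo[3.2.1]octan-7-one core: C1 quaternary with C7=O and the butenolide arm, C2 methyl, C3, C4, C5 with O6 and isopropenyl, C8 with the propanoate arm)

1. Last disconnections: the butenolide from a C1 allyl group by cross-metathesis and alkene isomerisation; the O6–C7 lactone and the C5 isopropenyl group by isopropenyl addition to a C5 ketone with lactonisation onto the axial C7 ester.
2. Key disconnection: the carbocycle C1–C2–C3–C4–C5–C8 by a one-pot formal [3+3] annulation that makes C1–C8 (lactone enolate + nitroalkene, Michael) and C3–C4 (Nef, then aldol condensation) from a C1–C2–C3 lactone and a C8–C5–C4 nitroalkene that carries the propanoate arm.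
3. Enabling feature: C5 is a carbinol carbon flanked by C4 and C8, that is a masked ketone with its α and α′ carbons, and it stands 1,4 to the carboxyl C7 on C1 (a 1,4-dicarbonyl, hence nitroalkene umpolung); C7 and C3 are also 1,4 through C1–C2 and can be tied as a γ-lactone acetal.
4. This menthyloxy-γ-lactone ring (C7(=O)–O–C3) is not in the target: its acetal centre sets C2 (cuprate, anti), then C1 (anti to the C2 methyl), and it is cleaved inside the key step; epimers at C1 of the precursor, at the nitro carbon and at C8 converge (enolisation, Nef, equilibration).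
5. Ring order: temporary γ-lactone (purchased) → cyclohexenone carbocycle → bridging γ-lactone → butenolide double bond moved into the ring.

Key step: step 3

Assumption: compound 1, the enantiomer of the common l-menthol-derived butenolide, is taken as purchasable; otherwise it is one acetalisation/crystallisation from 5-hydroxyfuran-2(5H)-one and (1S,2R,5S)-menthol.

**Step 1**
Reactants: 1 (5S)-5-{[(1S,2R,5S)-menthyl]oxy}furan-2(5H)-one
Product: 3 (3S,4S,5S)-4-methyl-5-{[(1S,2R,5S)-menthyl]oxy}-3-(prop-2-en-1-yl)oxolan-2-one, via lithium enolate 2 (not isolated)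
Conditions: Me2CuLi (MeLi, CuI), Et2O/THF, −78 °C; then allyl bromide, DMPU, −78 → −20 °C
Reagents that add atoms: lithium dimethylcuprate ([Li+].C[Cu-]C); allyl bromide (C=CCBr)
Why: Gilman cuprate 1,4-addition to the γ-alkoxybutenolide should occur anti to the menthyloxy group (auxiliary control, sets the future C2), and the lithium enolate is C-allylated trans to the new methyl (tandem conjugate addition–enolate alkylation); the configuration at the allylated carbon is erased in step 3.

**Step 2**
Reactants: 4 methyl 4-oxobutanoate; 5 nitroethane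
Product: 8 methyl (E)-5-nitrohex-4-enoate, via nitro alcohol 6 (not isolated), via mesylate 7 (not isolated)
Conditions: 5 (3 equiv), DBU (5 mol%), THF, 0 °C; then MsCl, Et3N, −10 → 0 °C
Reagents that add atoms: none
Why: Henry (nitroaldol) addition followed by mesylation and E1cB elimination should give the more stable (E)-2-nitroalkene, and cold in-situ mesylation forestalls lactonisation of the γ-hydroxy ester; no stereocentre survives.

**Step 3**
Reactants: 3 (3S,4S,5S)-4-methyl-5-{[(1S,2R,5S)-menthyl]oxy}-3-(prop-2-en-1-yl)oxolan-2-one; 8 methyl (E)-5-nitrohex-4-enoate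
Product: 12 (1R,2R,6R)-6-(2-carboxyethyl)-2-methyl-5-oxo-1-(prop-2-en-1-yl)cyclohex-3-ene-1-carboxylic acid, via lithium nitronate 9 (not isolated), via keto lactone 10 (not isolated), via keto aldehyde acid 11 (not isolated)
Conditions: LDA, THF, −78 °C; 8, −78 → −40 °C; cannulate into 4 M H2SO4, 0 °C; then NaOH (aq.), MeOH, 0 → 23 °C (menthol extracted from the basic phase); HCl to pH 2
Reagents that add atoms: water (O); sodium hydroxide ([Na+].[OH-])
Why: LDA gives the tetrasubstituted lactone enolate of 3, which adds to the β-carbon of 8 (Michael addition, C1–C8 bond) to give nitronate 9; inverse quench into cold acid converts 9 into methyl ketone 10 (Nef reaction); hydroxide then opens the acylal lactone at C7 with loss of menthoxide to give 11, whose methyl-ketone enolate attacks the freed C3 aldehyde and dehydrates (aldol condensation, C3–C4 bond) while the side-chain ester is saponified. The closest known reaction types are the enolate–nitroalkene Michael/Nef synthesis of 1,4-dicarbonyl compounds and the Robinson-type intramolecular aldol cyclodehydration, here joined as a formal [3+3] annulation. The carbocycle closes by a 6-(enolendo)-exo-trig aldol followed by E1cB dehydration; the C8 enolate could only form a four-membered ring, and the 5-(enolendo) Claisen closure onto C7 is Baldwin-disfavoured. The quaternary C1 centre is set by attack of the nitroalkene on the enolate face anti to the adjacent C2 methyl in the rigid five-membered ring, C2 is carried from step 1, the nitro-bearing carbon is erased by the Nef reaction, and C8 forms as an epimer mixture that is corrected thermodynamically in step 5. The step needs C–C bond formation instead of proton transfer from the γ-CH of 8 (lithium enolate, low temperature), and ring closure before enolisation of the aldehyde α-carbon C2 (the unhindered methyl ketone should enolise faster than the hindered aldehyde; cold, short base stage).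

**Step 4**
Reactants: 12 (1R,2R,6R)-6-(2-carboxyethyl)-2-methyl-5-oxo-1-(prop-2-en-1-yl)cyclohex-3-ene-1-carboxylic acid
Product: 13 methyl (1R,2R,6R)-6-(3-methoxy-3-oxopropyl)-2-methyl-5-oxo-1-(prop-2-en-1-yl)cyclohex-3-ene-1-carboxylate
Conditions: MeI, K2CO3, DMF, 23 °C
Reagents that add atoms: iodomethane (CI)
Why: SN2 O-alkylation of both carboxylates (carboxylate esterification) needs no addition to the hindered C7 carbonyl, so the neopentyl-type acid should esterify as readily as the side-chain acid.

**Step 5**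
Reactants: 13 methyl (1R,2R,6R)-6-(3-methoxy-3-oxopropyl)-2-methyl-5-oxo-1-(prop-2-en-1-yl)cyclohex-3-ene-1-carboxylate
Product: 14 methyl (1R,2R,6R)-2-(3-methoxy-3-oxopropyl)-6-methyl-3-oxo-1-(prop-2-en-1-yl)cyclohexane-1-carboxylate
Conditions: [(Ph3P)CuH]6, H2O, benzene/THF, 23 °C; then NaOMe (cat.), MeOH, 23 °C
Reagents that add atoms: none
Why: Copper hydride conjugate reduction (Stryker's reagent) is selective for the enone over the allyl alkene and the esters, and methoxide equilibration α to the ketone should funnel the C8 epimers to the one with the side chain equatorial and cis to the C2 methyl, which axial protonation anti to the axial C7 ester also favours.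

**Step 6**
Reactants: 14 methyl (1R,2R,6R)-2-(3-methoxy-3-oxopropyl)-6-methyl-3-oxo-1-(prop-2-en-1-yl)cyclohexane-1-carboxylate
Product: 16 methyl 3-[(1R,2R,5S,8R)-2-methyl-7-oxo-5-(prop-1-en-2-yl)-1-(prop-2-en-1-yl)-6-oxabicyclo[3.2.1]octan-8-yl]propanoate, via magnesium alkoxide 15 (not isolated)
Conditions: CH2=C(CH3)MgBr, CeCl3, THF, −78 → 23 °C
Reagents that add atoms: isopropenylmagnesium bromide (C=C(C)[Mg]Br)
Why: Organocerium 1,2-addition should take place on the ketone only and from the equatorial direction, because the axial C7 ester on C1 blocks axial attack, and the resulting axial alkoxide closes onto that ester (γ-lactonisation by acyl substitution) to form the bridged lactone and set C5.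

**Step 7**
Reactants: 16 methyl 3-[(1R,2R,5S,8R)-2-methyl-7-oxo-5-(prop-1-en-2-yl)-1-(prop-2-en-1-yl)-6-oxabicyclo[3.2.1]octan-8-yl]propanoate; 17 3-methylideneoxolan-2-one
Product: 18 methyl 3-[(1R,2R,5S,8R)-2-methyl-7-oxo-1-[(2E)-2-(2-oxooxolan-3-ylidene)ethyl]-5-(prop-1-en-2-yl)-6-oxabicyclo[3.2.1]octan-8-yl]propanoate
Conditions: 17 (5 equiv), second-generation Hoveyda–Grubbs catalyst RuCl2(H2IMes)(=CH-C6H4-2-OiPr) (5 mol%), 2,6-dichloro-1,4-benzoquinone (10 mol%), CH2Cl2, 40 °C
Reagents that add atoms: none
Why: Olefin cross-metathesis of the monosubstituted allyl alkene with α-methylene-γ-butyrolactone should leave the hindered isopropenyl group untouched, the quinone suppresses premature isomerisation, and E/Z isomers of the alkylidene lactone converge in step 8.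

**Step 8**
Reactants: 18 methyl 3-[(1R,2R,5S,8R)-2-methyl-7-oxo-1-[(2E)-2-(2-oxooxolan-3-ylidene)ethyl]-5-(prop-1-en-2-yl)-6-oxabicyclo[3.2.1]octan-8-yl]propanoate
Product: 19 methyl 3-[(1R,2R,5S,8R)-2-methyl-7-oxo-1-[2-(2-oxo-2,5-dihydrofuran-3-yl)ethyl]-5-(prop-1-en-2-yl)-6-oxabicyclo[3.2.1]octan-8-yl]propanoate
Conditions: RhCl3·3H2O (5 mol%), EtOH, 75 °C
Reagents that add atoms: none
Why: Rhodium hydride-mediated alkene isomerisation (hydrometalation/β-hydride elimination) should move the exocyclic double bond of the α-alkylidene lactone into the ring to give the more stable 2(5H)-furanone; the isopropenyl group has no productive migration path and no stereocentre is touched.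

**Compound list**

1 | (5S)-5-{[(1S,2R,5S)-menthyl]oxy}furan-2(5H)-one | O=C1C=C[C@@H](O[C@H]2C[C@@H](C)CC[C@@H]2C(C)C)O1 | starting material
2 | lithium (4S,5S)-4-methyl-5-menthyloxy-4,5-dihydrofuran-2-olate | O1[C@H](O[C@H]2C[C@@H](C)CC[C@@H]2C(C)C)[C@@H](C)C=C1[O-].[Li+] | intermediate
3 | (3S,4S,5S)-4-methyl-5-{[(1S,2R,5S)-menthyl]oxy}-3-(prop-2-en-1-yl)oxolan-2-one | O1[C@H](O[C@H]2C[C@@H](C)CC[C@@H]2C(C)C)[C@@H](C)[C@H](CC=C)C1=O | intermediate
4 | methyl 4-oxobutanoate | COC(=O)CCC=O | starting material
5 | nitroethane | CC[N+](=O)[O-] | starting material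
6 | methyl 4-hydroxy-5-nitrohexanoate (diastereomer mixture) | COC(=O)CCC(O)C(C)[N+](=O)[O-] | intermediate
7 | methyl 4-(methanesulfonyloxy)-5-nitrohexanoate | COC(=O)CCC(OS(C)(=O)=O)C(C)[N+](=O)[O-] | intermediate
8 | methyl (E)-5-nitrohex-4-enoate | COC(=O)CC/C=C(\C)[N+](=O)[O-] | intermediate
9 | lithium nitronate of the Michael adduct (lactone carbons arranged as in 10; side-chain CH as epimer mixture) | O1[C@H](O[C@H]2C[C@@H](C)CC[C@@H]2C(C)C)[C@@H](C)[C@@](CC=C)(C1=O)C(CCC(=O)OC)C(C)=[N+]([O-])[O-].[Li+] | intermediate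
10 | methyl 4-[(3R,4S,5S)-4-methyl-5-{[(1S,2R,5S)-menthyl]oxy}-2-oxo-3-(prop-2-en-1-yl)oxolan-3-yl]-5-oxohexanoate (epimer mixture at hexanoate C4) | O1[C@H](O[C@H]2C[C@@H](C)CC[C@@H]2C(C)C)[C@@H](C)[C@@](CC=C)(C1=O)C(CCC(=O)OC)C(C)=O | intermediate
11 | (2R,3S)-2-(6-methoxy-2,6-dioxohexan-3-yl)-3-methyl-4-oxo-2-(prop-2-en-1-yl)butanoic acid (present as sodium salt) | O=C[C@@H](C)[C@@](CC=C)(C(=O)O)C(CCC(=O)OC)C(C)=O | intermediate
12 | (1R,2R,6R)-6-(2-carboxyethyl)-2-methyl-5-oxo-1-(prop-2-en-1-yl)cyclohex-3-ene-1-carboxylic acid | O=C1C=C[C@@H](C)[C@@](CC=C)(C(=O)O)[C@H]1CCC(=O)O | intermediate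
13 | methyl (1R,2R,6R)-6-(3-methoxy-3-oxopropyl)-2-methyl-5-oxo-1-(prop-2-en-1-yl)cyclohex-3-ene-1-carboxylate | O=C1C=C[C@@H](C)[C@@](CC=C)(C(=O)OC)[C@H]1CCC(=O)OC | intermediate
14 | methyl (1R,2R,6R)-2-(3-methoxy-3-oxopropyl)-6-methyl-3-oxo-1-(prop-2-en-1-yl)cyclohexane-1-carboxylate | O=C1CC[C@@H](C)[C@@](CC=C)(C(=O)OC)[C@H]1CCC(=O)OC | intermediate
15 | bromomagnesium alkoxide of the tertiary isopropenyl carbinol (O axial, cis to the C7 ester) | C=C(C)[C@]1(O[Mg]Br)CC[C@@H](C)[C@@](CC=C)(C(=O)OC)[C@H]1CCC(=O)OC | intermediate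
16 | methyl 3-[(1R,2R,5S,8R)-2-methyl-7-oxo-5-(prop-1-en-2-yl)-1-(prop-2-en-1-yl)-6-oxabicyclo[3.2.1]octan-8-yl]propanoate | C=C(C)[C@@]12CC[C@@H](C)[C@@](CC=C)(C(=O)O1)[C@H]2CCC(=O)OC | intermediate
17 | 3-methylideneoxolan-2-one (α-methylene-γ-butyrolactone) | C=C1CCOC1=O | starting material
18 | methyl 3-[(1R,2R,5S,8R)-2-methyl-7-oxo-1-[(2E)-2-(2-oxooxolan-3-ylidene)ethyl]-5-(prop-1-en-2-yl)-6-oxabicyclo[3.2.1]octan-8-yl]propanoate | C=C(C)[C@@]12CC[C@@H](C)[C@@](C/C=C3\CCOC3=O)(C(=O)O1)[C@H]2CCC(=O)OC | intermediate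
19 | methyl 3-[(1R,2R,5S,8R)-2-methyl-7-oxo-1-[2-(2-oxo-2,5-dihydrofuran-3-yl)ethyl]-5-(prop-1-en-2-yl)-6-oxabicyclo[3.2.1]octan-8-yl]propanoate | C=C(C)[C@@]12CC[C@@H](C)[C@@](CCC3=CCOC3=O)(C(=O)O1)[C@H]2CCC(=O)OC | target

**Step count and risks**

Total step count: 8. Longest linear sequence: 7 (steps 1, 3, 4, 5, 6, 7, 8); step 2 is the side branch.

Steps most likely to fail:

1. Step 3. Proton transfer from the γ-CH of 8 to the hindered enolate may outrun conjugate addition; facial selectivity at C1 may erode because the menthyloxy group sits on the attacked face; the Nef stage may stall at the nitro compound; the aldehyde α-carbon C2 may enolise before ring closure. The fallback sets out from 3: silylation of its lithium enolate (LDA, TMSCl, THF, −78 °C) gives the trimethylsilyl ketene acetal F1. A Lewis acid-promoted Mukaiyama–Michael addition of F1 to 8 (SnCl4, CH2Cl2, −78 °C), with hydrolytic work-up that turns the silyl nitronate into the ketone, gives isolated keto lactone 10. Compound 10 is then cyclised separately (aqueous NaOH/MeOH, or aqueous HCl then TsOH in toluene if C2 suffers in base). The route is rejoined at 10 and continues to 12.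

2. Step 7. Cross-metathesis at the congested alkene next to the quaternary carbon may be unproductive (homodimerisation of 16, isomerisation of 17, slow turnover). The fallback sets out from 14: ozonolysis of the allyl group (O3, CH2Cl2/MeOH, −78 °C; Me2S) gives the keto aldehyde F2. Aldehyde-selective Horner–Wadsworth–Emmons olefination with diethyl (2-oxooxolan-3-yl)phosphonate (LiCl, DBU, MeCN) gives the alkylidene lactone ketone F3. Isopropenyl organocerium addition with lactonisation, as in step 6, then gives 18, where the route is rejoined.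

3. Step 8. Double-bond migration may be incomplete, or the tertiary allylic C5–O6 bond may ionise under the mildly acidic conditions. The fallback sets out from 18: 1,4-reduction of the alkylidene lactone with potassium tri-sec-butylborohydride (THF, −78 °C) and trapping of the enolate with S-phenyl benzenethiosulfonate gives the α-phenylsulfanyl lactone F4. Oxidation at sulfur (mCPBA, CH2Cl2, −78 °C) gives the sulfoxide F5. Thermal syn-elimination into the ring (toluene, 110 °C, CaCO3) gives 19 directly.

**Further compounds**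

F1 | step 3 | {[(4S,5S)-4-methyl-5-{[(1S,2R,5S)-menthyl]oxy}-3-(prop-2-en-1-yl)-4,5-dihydrofuran-2-yl]oxy}trimethylsilane | O1[C@H](O[C@H]2C[C@@H](C)CC[C@@H]2C(C)C)[C@@H](C)C(CC=C)=C1O[Si](C)(C)C
F2 | step 7 | methyl (1R,2R,6R)-2-(3-methoxy-3-oxopropyl)-6-methyl-3-oxo-1-(2-oxoethyl)cyclohexane-1-carboxylate | O=C1CC[C@@H](C)[C@@](CC=O)(C(=O)OC)[C@H]1CCC(=O)OC
F3 | step 7 | methyl (1R,2R,6R)-2-(3-methoxy-3-oxopropyl)-6-methyl-3-oxo-1-[(2E)-2-(2-oxooxolan-3-ylidene)ethyl]cyclohexane-1-carboxylate | O=C1CC[C@@H](C)[C@@](C/C=C2\CCOC2=O)(C(=O)OC)[C@H]1CCC(=O)OC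
F4 | step 8 | methyl 3-[(1R,2R,5S,8R)-2-methyl-7-oxo-1-{2-[2-oxo-3-(phenylsulfanyl)oxolan-3-yl]ethyl}-5-(prop-1-en-2-yl)-6-oxabicyclo[3.2.1]octan-8-yl]propanoate (epimer mixture at the sulfur-bearing carbon) | C=C(C)[C@@]12CC[C@@H](C)[C@@](CCC3(Sc4ccccc4)CCOC3=O)(C(=O)O1)[C@H]2CCC(=O)OC
F5 | step 8 | methyl 3-[(1R,2R,5S,8R)-2-methyl-7-oxo-1-{2-[2-oxo-3-(phenylsulfinyl)oxolan-3-yl]ethyl}-5-(prop-1-en-2-yl)-6-oxabicyclo[3.2.1]octan-8-yl]propanoate (diastereomer mixture) | C=C(C)[C@@]12CC[C@@H](C)[C@@](CCC3(S(=O)c4ccccc4)CCOC3=O)(C(=O)O1)[C@H]2CCC(=O)OC
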